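## Structural features

The target 10 is a flavone in which a benzopyran-4-one (ring A fused to ring C through C4a–C8a) carries ring B, a 2,4-dihydroxyphenyl group, on C2 through the C2–C1' bond. Ring A is fully substituted, with hydroxyls at C5 and C7 and 3-methylbut-2-enyl (prenyl) groups at C6 and C8, and ring B has hydroxyls at C2' and C4'. There is no stereocentre and no stereogenic double bond, so no configuration has to be set or preserved. The fragile parts are the two trisubstituted prenyl alkenes, which lie beside free phenols and close onto them under acid to give dimethylchromans, and the electron-rich polyphenol itself, which is air-sensitive under base; hydrogenolysis and strong oxidants are therefore excluded. The real difficulty is threefold: a ring A in which every carbon is substituted, a ring C that must close from the ring A oxygen although ring B also carries an ortho oxygen (O2') that could close the other way, and a final deprotection next to acid-sensitive alkenes. Opened at O1–C2, ring A is a 3,5-diprenylphloracetophenone that is symmetric about its C1–C4 axis, so its two free ring carbons and its two ortho oxygens are equivalent. The key step exploits C2 of ring C: it is a single carbon at the carbonyl oxidation level whose only carbon neighbours are C3 (the methyl carbon of a ring A acetophenone) and C1' (the ipso carbon of ring B), so it can be delivered as carbon monoxide between an enolate and an aryl halide.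

## Logic of the disconnections

**10 ⇒ 9.** The four O–CH2 acetal bonds on O5, O7, O2' and O4' are cut, so that all four phenols appear masked as methoxymethyl ethers. The phenols have to pass a basic palladium step as non-nucleophilic ethers, and O2' must stay masked until ring C exists. Nothing is gained in skeleton; the gain is that one kind of group is removed in a single operation. The forward cleavage must not protonate the prenyl alkenes beside the phenols it sets free.

**9 ⇒ 8.** The O1–C2 bond of ring C is cut, which converts the pyranone into a 1-(2-hydroxyaryl)-3-aryl-1,3-diketone. This opens the only heterocycle and leaves two arenes joined by an acyclic three-carbon chain. The forward cyclodehydration must use the ring A oxygen and not O2'. This is met because the ring A hydroxyl is the only free phenol in 8 and, ring A being symmetric, either of its ortho oxygens gives the same pyranone.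

**8 ⇒ 4 + 6 + 7.** Both carbon–carbon bonds of C2 are cut, C2–C3 and C2–C1', and C2 itself becomes 7. The cut is placed here because a carbonyl-level carbon between a ketone methyl group and an aryl carbon is the retron of a carbonylative ketone arylation, so no benzoic acid derivative of ring B and no separate acyl-transfer step are needed. The molecule is divided into two arenes of similar size, each one or two steps from a commercial compound. The forward step must insert 7 faster than the aryl group couples directly with the enolate, must tolerate one chelated free phenol, two trisubstituted alkenes and four acetals, and must stop after one acylation.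

**4 ⇒ 3.** The two O–CH2 acetal bonds on O4 and O6 of the acetophenone are cut. The purpose is to leave exactly one hydroxyl free, the one hydrogen-bonded to the carbonyl, as the future O1. The forward etherification must stop at two groups, which the chelation of the last hydroxyl should ensure.

**3 ⇒ 1 + 2.** The two aryl–CH2 bonds at C3 and C5 of the acetophenone are cut (C8–C1'' and C6–C1'' of the target). 1 has only two free ring carbons and they are equivalent, so the cut raises no regiochemical question and leads to two bulk chemicals. The forward alkylation must go to carbon and not to oxygen, must put the second prenyl group on the other ring carbon and not on the first one again, and must stop at two.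

**6 ⇒ 5.** The two O–CH2 acetal bonds on ring B are cut. 5 already carries iodine on the carbon that becomes C1', ortho to one oxygen and para to the other, so neither a halogenation nor a halogen–metal exchange is needed. The only demand is complete etherification that leaves the C–I bond alone.

## Other disconnections considered

Alternative 1: The cut runs through ring A: C5–C6, C7–C8 and C4a–C5 are disconnected, so that ring A would be built last on a preformed 2-aryl-4-pyranone. In the forward step, irradiation of the diazo ketone 2-[2,4-bis(methoxymethoxy)phenyl]-6-(2-diazo-5-methylhex-4-enoyl)-4H-pyran-4-one A1 would trigger a Wolff rearrangement to a vinylketene whose vinyl unit is the pyranone C5=C6 bond. [2+2] cycloaddition of this ketene with the siloxyalkyne triisopropyl[(5-methylhex-4-en-1-ynyl)oxy]silane A2 would form C5–C6 and C7–C8. Four-electron ring opening of the cyclobutenone, six-electron electrocyclisation (C4a–C5) and tautomerisation would then give the 5-hydroxy-7-silyloxy flavone A3.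

In its favour, every substituent of ring A is placed by the connectivity of the partners, no phloroglucinol has to be C-alkylated, and O5 and O7 emerge differentiated. On regiocontrol of ring A this plan is better than the chosen one, whose first step is a statistical dialkylation.

Against it, A1 and A2 each need a multi-step preparation. The carbene from A1 has an adjacent allylic CH2, so a 1,2-hydrogen shift can compete with the Wolff shift. The tethered alkenes can intercept carbene or ketene. The pyranone double bond, part of a cross-conjugated vinylogous ester, is a reluctant partner in the electrocyclisation.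

In comparison, the mechanism is a pericyclic cascade that forms three C–C bonds and a ring, against a catalytic cycle that forms two C–C bonds and no ring. After A3 the silyl and acetal groups still have to be removed with acid, so the endgame risk is equal. In step count it would be several times longer than the five steps of the chosen plan.

Alternative 2: The cut is made in the side chains, at the two trisubstituted C=C bonds of the prenyl groups, which are traced back to allyl groups. In the forward step, the diallyl flavone tetraacetate A4 would undergo double cross-metathesis with an excess of 2-methylbut-2-ene A5 over the second-generation Grubbs catalyst to give the diprenyl tetraacetate A6. Mild basic deacetylation would then give 10.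

In its favour, allyl groups can be placed on ring A by aromatic Claisen rearrangement with defined regiochemistry. Terminal alkenes are protonated far less readily than prenyl groups, so acid-mediated steps could be finished before the prenyl groups exist. The last step would be a base-mediated ester cleavage. On control of the C-alkylation and on an acid-free final step this plan is better than the chosen one.

Against it, the step forms no bond of the flavone skeleton, so rings A, B and C still have to be joined by other means, for instance by the same carbonylative coupling carried out before the side chains are completed. It adds a protecting-group exchange and a ruthenium step. A5 is volatile and has to be used in large excess in a closed vessel. Both hindered allyl groups of A4 must react completely, since mixed allyl/prenyl material would be hard to separate from A6. Alkene migration to propenyl groups is a known side path of such catalysts.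

In comparison, the skeleton is the same and only the timing of the side chains differs. The mechanism is metallacyclobutane exchange against ionic alkylation. It costs about three to four steps more. Its allyl-to-prenyl idea is kept as the fallback for step 1.

Alternative 3: The cut is made in ring B, at C1'–C2' and C5'–C6'. In the forward step, 2-ethynyl-5,7-bis(methoxymethoxy)-6,8-bis(3-methylbut-2-enyl)-4H-chromen-4-one A7 would react with the diene 1-methoxy-1,3-bis(trimethylsilyloxy)buta-1,3-diene A8 in a Diels–Alder reaction. Elimination of the methoxy group and desilylation would aromatise the new ring to the 2',4'-dihydroxy flavone A9.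

In its favour, the polarisation of A8 sets the 2',4'-dioxygenation pattern, the ring B phenols arrive free and need no protecting groups, and neither palladium nor carbon monoxide gas is used. On hazard and on ring B protection it is better than the chosen plan. On regiochemical certainty of ring B it is equal, since the chosen plan buys that pattern in 5.

Against it, A7 already contains all of rings A and C with both prenyl groups and an alkyne at C2, so the difficult part of the molecule is not simplified. The alkyne is activated only through the C2=C3–C4=O system and is a modest dienophile. A8 is a nucleophilic, moisture-sensitive ketene acetal that could also add to C2 of the chromone.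

In comparison, it builds a ring by cycloaddition on a precious late intermediate, whereas the chosen plan joins two simple arenes early. A9 still needs acidic removal of two acetals, so the endgame is equal. The linear sequence would be clearly longer.

Key step: step 4

Remark: atom labels follow flavone numbering (O1, C2–C8a, C1'–C6'). The structures of 4, 6 and 8 map atom for atom onto the target. 4-Iodoresorcinol 5 is assumed to be a catalogue compound, which makes a halogen–lithium exchange on the way to 6 unnecessary.

## Route

Step 1
Reactants: 1 2,4,6-trihydroxyacetophenone; 2 prenyl bromide (1-bromo-3-methylbut-2-ene)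
Product: 3 1-[2,4,6-trihydroxy-3,5-bis(3-methylbut-2-enyl)phenyl]ethanone
Conditions: 2 (2.1 equiv), 10% aq KOH, 0 °C → rt; then aq citric acid to pH 4
Reagents that add atoms: none
Why: C-alkylation of an ambident phloroglucinol phenoxide by an allylic bromide (C-prenylation); in water the phenoxide oxygens are hydrogen-bonded, so the soft electrophile should attack the two equivalent free ring carbons. The symmetry of 1 means no regiochemical choice exists.

Step 2
Reactants: 3 1-[2,4,6-trihydroxy-3,5-bis(3-methylbut-2-enyl)phenyl]ethanone
Product: 4 1-[2-hydroxy-4,6-bis(methoxymethoxy)-3,5-bis(3-methylbut-2-enyl)phenyl]ethanone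
Conditions: MOMCl (2.3 equiv), i-Pr2NEt (3 equiv), CH2Cl2, 0 °C → rt
Reagents that add atoms: chloromethyl methyl ether, COCCl
Why: Williamson-type O-alkylation with an α-chloro ether; the most acidic 4-hydroxyl and one of the two equivalent ortho hydroxyls should react, while the last hydroxyl is held in a hydrogen bond to the acetyl carbonyl and stays free. That free hydroxyl is the later O1.

Step 3
Reactants: 5 4-iodoresorcinol (4-iodobenzene-1,3-diol)
Product: 6 1-iodo-2,4-bis(methoxymethoxy)benzene
Conditions: MOMCl (2.5 equiv), i-Pr2NEt (3.5 equiv), CH2Cl2, 0 °C → rt
Reagents that add atoms: chloromethyl methyl ether, COCCl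
Why: Williamson-type O-alkylation of both phenols with an α-chloro ether; the aryl iodide is inert to amine base at room temperature, so the halogen needed for oxidative addition is carried through unchanged.

Step 4
Reactants: 4 1-[2-hydroxy-4,6-bis(methoxymethoxy)-3,5-bis(3-methylbut-2-enyl)phenyl]ethanone; 6 1-iodo-2,4-bis(methoxymethoxy)benzene; 7 carbon monoxide
Product: 8 1-[2-hydroxy-4,6-bis(methoxymethoxy)-3,5-bis(3-methylbut-2-enyl)phenyl]-3-[2,4-bis(methoxymethoxy)phenyl]propane-1,3-dione
Conditions: 6 (1.1 equiv), Pd(OAc)2 (5 mol %), Xantphos (7.5 mol %), MgCl2 (3 equiv), NEt3 (5 equiv), CO (balloon, about 1 bar), 1,4-dioxane, 80 °C; aq NH4Cl work-up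
Reagents that add atoms: none
Why: Pd(OAc)2 and Xantphos are reduced in the flask to a zerovalent palladium bisphosphine complex, which adds oxidatively to the C–I bond of 6, and 7 inserts into the aryl–palladium bond to give a divalent aroylpalladium iodide (C2–C1'). MgCl2 and NEt3 convert 4 into its magnesium phenoxide and, by soft enolisation of the chelated carbonyl, into the enolate, whose methyl carbon is acylated at palladium with reductive elimination (C2–C3) and return of zerovalent palladium. If the aroyl group is transferred to the phenoxide oxygen first, the aryl ester is set up for a Baker–Venkataraman acyl shift under the same soft-enolisation conditions, so both paths should end in the magnesium chelate of 8, which is released on mild work-up. The closest known reaction type is the palladium-catalysed carbonylative α-arylation of aryl methyl ketones with aryl iodides to 1,3-diketones, together with the carbonylative coupling of 2-hydroxyacetophenones with aryl halides. No ring is closed and no stereocentre is formed. The selectivity needed is carbonylative over direct α-arylation; CO pressure, the wide bite angle of Xantphos, which favours the acyl complex, and the ortho-alkoxy group of 6, which slows aryl–enolate reductive elimination, should secure it. A second acylation is not expected because 8 is held as a poorly nucleophilic magnesium diketonate, the trisubstituted prenyl alkenes are poor Heck acceptors, and the amine-buffered medium leaves all four acetals intact. The ring A hydroxyl is left free on purpose: as the only free phenol in 8 it fixes the direction of the later ring closure.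

Step 5
Reactants: 8 1-[2-hydroxy-4,6-bis(methoxymethoxy)-3,5-bis(3-methylbut-2-enyl)phenyl]-3-[2,4-bis(methoxymethoxy)phenyl]propane-1,3-dione
Product: 10 2-(2,4-dihydroxyphenyl)-5,7-dihydroxy-6,8-bis(3-methylbut-2-enyl)-4H-chromen-4-one, via tetra-MOM flavone 9 (not isolated)
Conditions: 1.25 M HCl in MeOH, THF, 0 °C → rt (ring closure), then 40 °C (acetal removal); NaHCO3 quench
Reagents that add atoms: none
Why: Acid-catalysed cyclodehydration: the chelated ring A phenol adds to the ring B-side carbonyl of the enolised diketone (hemiketal) and loss of water closes the pyranone at O1–C2; the same acid then removes the four acetals by transacetalisation to MeOH. Closure should run in the right direction because the ring A hydroxyl is the only free phenol at the start and the other carbonyl lies between two ortho substituents, which disfavours attack from the ring B side even if O2' is unmasked early. Low acid strength and temperature are chosen to spare the prenyl alkenes.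

## Compound list

1 | 2,4,6-trihydroxyacetophenone | CC(=O)c1c(O)cc(O)cc1O | starting material
2 | prenyl bromide (1-bromo-3-methylbut-2-ene) | CC(C)=CCBr | starting material
3 | 1-[2,4,6-trihydroxy-3,5-bis(3-methylbut-2-enyl)phenyl]ethanone | CC(=O)c1c(O)c(CC=C(C)C)c(O)c(CC=C(C)C)c1O | intermediate
4 | 1-[2-hydroxy-4,6-bis(methoxymethoxy)-3,5-bis(3-methylbut-2-enyl)phenyl]ethanone | CC(=O)c1c(O)c(CC=C(C)C)c(OCOC)c(CC=C(C)C)c1OCOC | intermediate
5 | 4-iodoresorcinol (4-iodobenzene-1,3-diol) | Oc1ccc(I)c(O)c1 | starting material
6 | 1-iodo-2,4-bis(methoxymethoxy)benzene | COCOc1ccc(I)c(OCOC)c1 | intermediate
7 | carbon monoxide | [C-]#[O+] | starting material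
8 | 1-[2-hydroxy-4,6-bis(methoxymethoxy)-3,5-bis(3-methylbut-2-enyl)phenyl]-3-[2,4-bis(methoxymethoxy)phenyl]propane-1,3-dione | CC(C)=CCc1c(OCOC)c(CC=C(C)C)c(O)c(C(=O)CC(=O)c2ccc(OCOC)cc2OCOC)c1OCOC | intermediate
9 | 2-[2,4-bis(methoxymethoxy)phenyl]-5,7-bis(methoxymethoxy)-6,8-bis(3-methylbut-2-enyl)-4H-chromen-4-one | CC(C)=CCc1c(OCOC)c(CC=C(C)C)c2oc(-c3ccc(OCOC)cc3OCOC)cc(=O)c2c1OCOC | intermediate
10 | 2-(2,4-dihydroxyphenyl)-5,7-dihydroxy-6,8-bis(3-methylbut-2-enyl)-4H-chromen-4-one | CC(C)=CCc1c(O)c(CC=C(C)C)c2oc(-c3ccc(O)cc3O)cc(=O)c2c1O | target

## Step count and risks

Total: 5 steps. Longest linear sequence: 4 steps (1 → 3 → 4 → 8 → 10); the ring B branch (5 → 6) is one step.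

**Key step, step 4.** The most likely failure is a stall of the coupling. Either the aroyl group goes to the hindered phenoxide oxygen and the acyl shift to carbon stays incomplete, or enolisation of the doubly ortho-substituted, magnesium-chelated ketone is too slow, so that hydrodeiodination and direct arylation take over.

The fallback builds the same diketone by stepwise ionic acylation without palladium and sets out from 6. Iodine–magnesium exchange (i-PrMgCl·LiCl, THF, −20 °C) and carboxylation with CO2 would give 2,4-bis(methoxymethoxy)benzoic acid F1 after a citric acid work-up. Esterification of F1 with the free phenol of 4 (EDC·HCl, DMAP, CH2Cl2) would give 2-acetyl-3,5-bis(methoxymethoxy)-4,6-bis(3-methylbut-2-enyl)phenyl 2,4-bis(methoxymethoxy)benzoate F2. A Baker–Venkataraman rearrangement of F2 (KOtBu, THF, 0 °C → rt, aq NH4Cl work-up) would then move the aroyl group to the methyl carbon. The fallback comes back to the route at 8.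

**Step 1.** The most likely failure is loss of selectivity in the alkylation. Mono-alkylation, a second alkylation on the same ring carbon with loss of aromaticity, O-alkylation and a third alkylation all compete, because every product is still a nucleophilic phenoxide.

The fallback places allyl groups by sigmatropic rearrangement and converts them into prenyl groups later; it sets out from 1. O-Allylation (allyl bromide, K2CO3, acetone, reflux) would give 1-[2-hydroxy-4,6-bis(prop-2-enyloxy)phenyl]ethanone F3. Double aromatic Claisen rearrangement (N,N-diethylaniline, 200 °C) would give 1-[2,4,6-trihydroxy-3,5-bis(prop-2-enyl)phenyl]ethanone F4; an allyl group that finds its ortho carbon occupied moves on to the remaining free carbon. Etherification as in step 2 would give 1-[2-hydroxy-4,6-bis(methoxymethoxy)-3,5-bis(prop-2-enyl)phenyl]ethanone F5. Double cross-metathesis of F5 with 2-methylbut-2-ene A5 (second-generation Grubbs catalyst, CH2Cl2, 40 °C, closed vessel) would convert both allyl groups into prenyl groups. The fallback comes back to the route at 4 and replaces steps 1 and 2.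

**Step 5.** Two processes threaten this step. Once the flanking phenols are free, protonation of the prenyl alkenes can lead to ring closure onto oxygen or to addition of MeOH. Loss of the 2'-acetal before ring C has closed would open the way to closure from the ring B oxygen.

The fallback separates the two events and avoids protic acid in the deprotection; it sets out from 8. Cyclodehydration in an aprotic medium (pyridinium p-toluenesulfonate cat., toluene, 4 Å molecular sieves, 70 °C) would give 9, which is then isolated. The acetals would be cleaved with ZnBr2 and propane-1-thiol (CH2Cl2, 0 °C, short reaction time), the thiol trapping the methoxymethyl cation. The fallback comes back to the route at 10; no compound outside the list arises (F0).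

**Step 2.** The most likely failure is incomplete etherification of the 4-hydroxyl, which lies between two prenyl groups, or etherification of both chelated hydroxyls in its place.

The fallback is exhaustive protection followed by chelation-controlled release; it sets out from 3. NaH and MOMCl in DMF at 0 °C would give 1-[2,4,6-tris(methoxymethoxy)-3,5-bis(3-methylbut-2-enyl)phenyl]ethanone F6. Brief treatment of F6 with 0.2 M HCl in MeOH at 0 °C should cleave one acetal ortho to the carbonyl first, since the phenol set free is stabilised by the hydrogen bond. The fallback comes back to the route at 4.

## Further compounds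

F1 | step 4 | 2,4-bis(methoxymethoxy)benzoic acid | COCOc1ccc(C(=O)O)c(OCOC)c1
F2 | step 4 | 2-acetyl-3,5-bis(methoxymethoxy)-4,6-bis(3-methylbut-2-enyl)phenyl 2,4-bis(methoxymethoxy)benzoate | CC(=O)c1c(OC(=O)c2ccc(OCOC)cc2OCOC)c(CC=C(C)C)c(OCOC)c(CC=C(C)C)c1OCOC
F3 | step 1 | 1-[2-hydroxy-4,6-bis(prop-2-enyloxy)phenyl]ethanone | CC(=O)c1c(O)cc(OCC=C)cc1OCC=C
F4 | step 1 | 1-[2,4,6-trihydroxy-3,5-bis(prop-2-enyl)phenyl]ethanone | CC(=O)c1c(O)c(CC=C)c(O)c(CC=C)c1O
F5 | step 1 | 1-[2-hydroxy-4,6-bis(methoxymethoxy)-3,5-bis(prop-2-enyl)phenyl]ethanone | CC(=O)c1c(O)c(CC=C)c(OCOC)c(CC=C)c1OCOC
F0 | step 5 | none | none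
F6 | step 2 | 1-[2,4,6-tris(methoxymethoxy)-3,5-bis(3-methylbut-2-enyl)phenyl]ethanone | CC(=O)c1c(OCOC)c(CC=C(C)C)c(OCOC)c(CC=C(C)C)c1OCOC
A1 | alternative 1 | 2-[2,4-bis(methoxymethoxy)phenyl]-6-(2-diazo-5-methylhex-4-enoyl)-4H-pyran-4-one | CC(C)=CCC(=[N+]=[N-])C(=O)c1cc(=O)cc(-c2ccc(OCOC)cc2OCOC)o1
A2 | alternative 1 | triisopropyl[(5-methylhex-4-en-1-ynyl)oxy]silane | CC(C)=CCC#CO[Si](C(C)C)(C(C)C)C(C)C
A3 | alternative 1 | 2-[2,4-bis(methoxymethoxy)phenyl]-5-hydroxy-6,8-bis(3-methylbut-2-enyl)-7-(triisopropylsilyloxy)-4H-chromen-4-one | CC(C)=CCc1c(O[Si](C(C)C)(C(C)C)C(C)C)c(CC=C(C)C)c2oc(-c3ccc(OCOC)cc3OCOC)cc(=O)c2c1O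
A4 | alternative 2 | 2-(2,4-diacetoxyphenyl)-4-oxo-6,8-bis(prop-2-enyl)-4H-chromene-5,7-diyl diacetate | C=CCc1c(OC(C)=O)c(CC=C)c2oc(-c3ccc(OC(C)=O)cc3OC(C)=O)cc(=O)c2c1OC(C)=O
A5 | alternative 2 | 2-methylbut-2-ene | CC=C(C)C
A6 | alternative 2 | 2-(2,4-diacetoxyphenyl)-6,8-bis(3-methylbut-2-enyl)-4-oxo-4H-chromene-5,7-diyl diacetate | CC(C)=CCc1c(OC(C)=O)c(CC=C(C)C)c2oc(-c3ccc(OC(C)=O)cc3OC(C)=O)cc(=O)c2c1OC(C)=O
A7 | alternative 3 | 2-ethynyl-5,7-bis(methoxymethoxy)-6,8-bis(3-methylbut-2-enyl)-4H-chromen-4-one | CC(C)=CCc1c(OCOC)c(CC=C(C)C)c2oc(C#C)cc(=O)c2c1OCOC
A8 | alternative 3 | 1-methoxy-1,3-bis(trimethylsilyloxy)buta-1,3-diene | COC(O[Si](C)(C)C)=CC(=C)O[Si](C)(C)C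
A9 | alternative 3 | 2-(2,4-dihydroxyphenyl)-5,7-bis(methoxymethoxy)-6,8-bis(3-methylbut-2-enyl)-4H-chromen-4-one | CC(C)=CCc1c(OCOC)c(CC=C(C)C)c2oc(-c3ccc(O)cc3O)cc(=O)c2c1OCOC
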